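The starting material charged is conserved, so whatever has gone from it stands in products, and early on I took those to be the two adducts read.

| setting | oak | maple | flask |
|---|---|---|---|
| starting material | 0.50 M | 2 M | 1.0 M |
| reagent | 1 equiv | 1 equiv | 1.00 equiv |
| remark | run made earlier | run made earlier |  |
| time |  |  | 6.0 min |

| run | time / min | other mono adduct / % | single product / % |
|---|---|---|---|
| oak | 0.500 | 1.8 | 1.4 |
| oak | 0.833 | 1.6 | 2.1 |
| oak | 1.33 | 2.2 | 2.7 |
| oak | 2.00 | 4.2 | 3.2 |
| oak | 4.00 | 8.4 | 7.4 |
| oak | 6.00 | 12.9 | 7.9 |
| maple | 0.417 | 4.2 | 2.6 |
| maple | 1.33 | 11.1 | 9.1 |
| maple | 2.00 | 14.1 | 10.9 |
| maple | 3.00 | 17.9 | 12.6 |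
| maple | 5.00 | 23.7 | 15.0 |
| maple | 6.00 | 23.1 | 16.1 |

(scatter of a reading: 1 percentage point)

* equivalents of reagent to starting material, everything else as given, that leave most other mono adduct at 6.0 min
* the amount of other mono adduct then, in percent of the starting material charged
* the amount of other mono adduct with the amounts as given

At 1.33 min the maple run held 11.1% of other mono adduct and 9.1% of single product. Dividing their sum by that time and by the reagent charged gave a reading of 0.0759 /M/min for the two paths together.

So for the flask I took one over that constant times the charged reagent: the turnover time 13.2 min, a pseudo-first-order time with reagent held at its charge. The asked time is shorter than this, and the exponential of time over turnover time gave my estimate of 63.4% of the starting material left. Other mono adduct took 55.0% of what had reacted in that reading, so I reckoned 20.1% of it. But my reckoning lost no adduct, so it gave me no best charge.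

The forecast gave 16.5% as charged, below my figure, and 24.7% at 2.8 equiv, saying of its further step: “This assumed hidden step is what creates an interior optimum”.

The flask gave 17.7% as charged, and 32.2% at 3.78 equiv.

    starting material + reagent → single product + by-product (k = 0.0440 /M/min)
    starting material + reagent → other mono adduct + by-product (k = 0.0500 /M/min)
    reagent + single product → double product + by-product (k = 0.0590 /M/min)
    reagent + other mono adduct → double product + by-product (k = 0.0270 /M/min)
    single product → over-reaction product (k = 0.0520 /min)
    crystals ⇌ by-product, rate k6*(cs6 - [by-product]) while solid is left; crystals form when [by-product] > cs6 (solubility = 0.320 M, k = 1.30 /min)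

Starting material left at 6.00 min stood at 64%, against the 63.4% from my 13.2 min. Of the effects tried on other mono adduct as charged, the largest single one was the length of the run: the same flask left until 60.0 min held 31.7% instead of 17.7%. For the neighbour flask with 2.50 equiv of reagent, the turnover time shortens to 5.27 min, which puts starting material left at 32.0%; the simulation gave 32%.

Readings and results are simulated for substances that don't exist.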